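Ring atoms are numbered as in the name of the target: C1 (quaternary epoxide carbon), C2 (carbinol), C3=C4 (ring alkene), C5 (carbinol), C6 (epoxide CH), O7.

Assumption (chemistry): the sense of asymmetric induction in step 8 is assigned by analogy with the cyclopentadiene/ynal reactions of the same catalyst class; it would be checked on the first run and the mirror-image catalyst used if needed, with no other change.

## Analysis of the target

The target is a 7-oxabicyclo[4.1.0]hept-3-ene: a cyclohexene ring (C1–C6) in which every carbon is substituted, with the epoxide oxygen O7 bridging C1 and C6. It has four contiguous stereocentres, C5, C6, C1 and C2 (5S,6R,1S,2R). C1 is quaternary and carries the (E)-3-carboxybut-2-enyl chain. The hydroxyls at C2 and C5 are cis to each other and both anti to O7. The ring alkene C3=C4 is tetrasubstituted: C3 bears the (E)-hept-1-enyl group (a conjugated diene) and C4 the hydroxymethyl group.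

The ring sits at the oxidation level of an epoxidised dihydro-hydroquinone. Both carbinols are doubly activated, so loss of water or ionisation aromatises the ring, and a quinone cannot simply be reduced to this level without tautomerising to the arene. Acid threatens the epoxide and the allylic carbinols. Base threatens epoxide migration (Payne type), because both hydroxyls are anti to the epoxide. The diene is open to oxidation.

The feature that invites the key move: the carbinol carbons C2 and C5 lie 1,4 across the C3=C4 double bond and are cis, and the remaining ring bond C1–C6 is an epoxidised alkene. This cis-cyclohexa-2,5-diene-1,4-diol pattern is the retron of a [4+2] cycloaddition between an alkyne (C3≡C4) and an (E,E)-1,4-dioxygenated diene (C2=C1–C6=C5). The difficulty is to place five different substituents regiospecifically on six carbons and set four stereocentres, one quaternary, without ever passing through an aromatic ring.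

## Retrosynthetic reasoning

**18 ⇐ 17.** No skeletal bond is cut. The two hydroxyls and the acid are released together in one fluoride-mediated operation from two silyl ethers and a 2-(trimethylsilyl)ethyl ester, so that neither hydroxide nor acid meets the free epoxy diol.

**17 ⇐ 16.** The hydroxymethyl group at C4 is traced to a formyl group. The aldehyde is wanted earlier for two reasons: it activates the alkyne of the cycloaddition, and it keeps the C3=C4/heptenyl diene electron-poor while C1=C6 is oxidised.

**16 ⇐ 15.** The two C–O bonds of the epoxide are cut, leaving the C1=C6 alkene of cyclohexa-1,4-diene 15. In 15 both silyloxy groups lie on one face and flank this alkene, so an electrophilic oxygen donor must come from the other face. C1 and C6 are thus relayed from C2 and C5, in the anti sense the target needs.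

**15 ⇐ 10 + 14 (key disconnection).** The ring bonds C2–C3 and C4–C5 are cut. This opens the carbocycle into the acyclic (E,E)-bis(silyloxy)diene 10, which carries the C1 side chain, and ynal 14, which carries the heptenyl group and the future C4 carbon. The forward [4+2] cycloaddition closes the ring, installs the tetrasubstituted C3=C4 alkene with both substituents, sets C2 and C5 cis in one event, and leaves C1=C6 for the epoxide. The cut is made here because both precursors are acyclic, achiral and without stereocentres. The forward reaction must control regiochemistry (C1 side chain para to the formyl-bearing carbon) and the diene face (absolute configuration).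

**10 ⇐ 9.** The dienol silyl ether is traced to the γ-silyloxy enal 9 by vinylogous enolisation and O-silylation. Both enol ether geometries are dictated by the enal (s-trans conformation and allylic 1,3-strain), so no separate stereocontrol is needed.

**9 ⇐ 6 + 7; 6 ⇐ 5 + 4; 4 ⇐ 3 ⇐ 1 + 2.** The C=C bond of 9 is cut by a formyl-olefination between phosphonate 6 and aldehyde 7. The bond between the olefination reagent and the side chain is cut by C-alkylation of 5 with allylic bromide 4. Bromide 4 comes from ester 3 by allylic bromination, and 3 from tiglic acid 1 and alcohol 2.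

**14 ⇐ 12 ⇐ 11.** The ynal is cut at the formyl carbon and at the alkyne: two one-carbon homologations of (E)-oct-2-enal 11 through dibromodiene 12, which keep the E alkene.

## Alternatives that were turned down

**Alternative 1:** (the textbook route) Disconnect the epoxide and both carbinols back to a p-quinone monoketal. An arene carrying all five substituents is oxidatively dearomatised to bromo quinone monoketal A1. Asymmetric nucleophilic epoxidation of its enone C1=C6 bond gives epoxy ketone A2, followed by cross-coupling of the heptenyl group at C3, ketal hydrolysis and two separate carbonyl reductions. It was turned down for three reasons: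
- The pentasubstituted arene must be built in a long linear sequence.
- The stereocentres are set in three unrelated events: the epoxidation, then the reduction at C2 next to the quaternary centre, then the reduction at C5. Each needs its own anti selectivity.
- The cross-coupling and the reductions run on base-sensitive epoxy enones.

The step count would be well above that of the route below.

**Alternative 2:** Disconnect the two carbinol C–O bonds to a peroxide bridge. Photo-oxygenation of arene oxide A3 across C2/C5, anti to the epoxide, would give endoperoxide A4, and O–O reduction would give the cis-diol directly. It was turned down for four reasons: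
- An arene oxide racemises through its oxepin valence tautomer, so A3 cannot be carried as a single enantiomer and a late resolution would be unavoidable.
- A3 isomerises easily to a phenol.
- The heptenyl diene offers competing ene and [4+2] sites to the oxidant.
- A3 itself would cost about as many steps as the whole route below.

**Alternative 3:** Disconnect the ring alkene by metathesis. The epoxide stereocentres are set first in an acyclic allylic alcohol by asymmetric epoxidation and the chain is elaborated to enyne A5. Ring-closing enyne metathesis of A5 (second-generation Grubbs catalyst, ethylene) would form the C3=C4 bond, and a cross-metathesis would attach the pentyl terminus. It was turned down for four reasons: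
- The key step forms the ring but no stereocentre.
- C2 and C5 must be set one at a time by additions to α,β-epoxy aldehydes with uncertain acyclic control.
- Closing a tetrasubstituted ring alkene onto a 1,1-disubstituted olefin is slow.
- The cross-metathesis at a conjugated diene is unselective.

The linear sequence would be far longer.

Key step: step 8

## Route

Step 1
Reactants: 1 (2E)-2-methylbut-2-enoic acid (tiglic acid); 2 2-(trimethylsilyl)ethanol
Product: 3 2-(trimethylsilyl)ethyl (2E)-2-methylbut-2-enoate
Conditions: DCC, DMAP (cat.), CH2Cl2, 0 °C to rt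
Reagents that add atoms: none
Why: Steglich esterification; the fluoride-labile ester lets the acid be released at the very end together with the silyl ethers, without hydroxide.

Step 2
Reactants: 3 2-(trimethylsilyl)ethyl (2E)-2-methylbut-2-enoate
Product: 4 2-(trimethylsilyl)ethyl (2E)-4-bromo-2-methylbut-2-enoate
Conditions: NBS, AIBN (cat.), PhCF3, 80 °C
Reagents that add atoms: N-bromosuccinimide, O=C1CCC(=O)N1Br
Why: Wohl–Ziegler allylic bromination at the γ-methyl group through the delocalised allyl radical; the E geometry is the thermodynamic one and should be kept, and the minor 2-(bromomethyl) regioisomer would be removed by chromatography.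

Step 3
Reactants: 5 diethyl [(E)-2-(cyclohexylamino)ethenyl]phosphonate; 4 2-(trimethylsilyl)ethyl (2E)-4-bromo-2-methylbut-2-enoate
Product: 6 2-(trimethylsilyl)ethyl (2E)-6-(cyclohexylamino)-5-(diethoxyphosphoryl)-2-methylhexa-2,5-dienoate (enamine form, C5=C6 geometry undefined and irrelevant)
Conditions: NaH, THF, 0 °C; then 4, 0 °C to rt
Reagents that add atoms: none
Why: C-alkylation of the sodium aza-enolate of the β-enamino phosphonate at the carbon α to phosphorus (SN2 at a primary allylic bromide, alkene geometry untouched), the established way to α-substituted formyl-olefination reagents.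

Step 4
Reactants: 6 2-(trimethylsilyl)ethyl (2E)-6-(cyclohexylamino)-5-(diethoxyphosphoryl)-2-methylhexa-2,5-dienoate; 7 {[tert-butyl(dimethyl)silyl]oxy}acetaldehyde
Product: 9 2-(trimethylsilyl)ethyl (2E,5E)-7-{[tert-butyl(dimethyl)silyl]oxy}-5-formyl-2-methylhepta-2,5-dienoate, via unsaturated N-cyclohexyl aldimine 8 (not isolated)
Conditions: NaH, THF, 0 °C; 7, 0 °C to rt; then AcOH/NaOAc buffer (pH 4.5), Et2O, rt
Reagents that add atoms: water (O)
Why: Horner–Wadsworth–Emmons formyl-olefination gives the α,β-unsaturated aldimine, which the buffer hydrolyses to the α-substituted enal; the C5=C6 geometry of 9 does not matter because both isomers converge in step 5.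

Step 5
Reactants: 9 2-(trimethylsilyl)ethyl (2E,5E)-7-{[tert-butyl(dimethyl)silyl]oxy}-5-formyl-2-methylhepta-2,5-dienoate
Product: 10 2-(trimethylsilyl)ethyl (2E,5E,6E)-7-{[tert-butyl(dimethyl)silyl]oxy}-5-({[tert-butyl(dimethyl)silyl]oxy}methylidene)-2-methylhepta-2,6-dienoate
Conditions: TBSOTf, Et3N, Et2O, −78 to 0 °C; dilution with pentane, filtration, no aqueous work-up
Reagents that add atoms: tert-butyldimethylsilyl trifluoromethanesulfonate, CC(C)(C)[Si](C)(C)OS(=O)(=O)C(F)(F)F
Why: Vinylogous (γ) soft enolisation with O-silylation of the enal; the new enol ether next to the side chain should be E because the α-substituted enal reacts from its s-trans conformation, and the new C6=C7 enol ether should be E because allylic 1,3-strain with the fully substituted C5 forces the silyloxy group outward during γ-deprotonation.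

Step 6
Reactants: 11 (2E)-oct-2-enal
Product: 12 (3E)-1,1-dibromonona-1,3-diene
Conditions: CBr4, PPh3, CH2Cl2, 0 °C
Reagents that add atoms: carbon tetrabromide, BrC(Br)(Br)Br
Why: First stage of the Corey–Fuchs homologation (Wittig-type dibromo-olefination); the E alkene of the enal is not touched.

Step 7
Reactants: 12 (3E)-1,1-dibromonona-1,3-diene
Product: 14 (4E)-dec-4-en-2-ynal, via lithium enynide 13 (not isolated)
Conditions: n-BuLi (2.1 equiv), THF, −78 °C; DMF, −78 to −20 °C; inverse quench into aqueous KH2PO4/MTBE, 0 °C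
Reagents that add atoms: N,N-dimethylformamide, CN(C)C=O; n-butyllithium, [Li]CCCC (supplies the lithium of 13 only)
Why: Second stage of the Corey–Fuchs sequence (bromine–lithium exchange, elimination and deprotonation to the lithium acetylide) followed by formylation with DMF; the buffered inverse quench should release the ynal without conjugate addition of dimethylamine.

Step 8
Reactants: 10 2-(trimethylsilyl)ethyl (2E,5E,6E)-7-{[tert-butyl(dimethyl)silyl]oxy}-5-({[tert-butyl(dimethyl)silyl]oxy}methylidene)-2-methylhepta-2,6-dienoate; 14 (4E)-dec-4-en-2-ynal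
Product: 15 2-(trimethylsilyl)ethyl (2E)-4-{(3R,6S)-3,6-bis{[tert-butyl(dimethyl)silyl]oxy}-4-formyl-5-[(1E)-hept-1-en-1-yl]cyclohexa-1,4-dien-1-yl}-2-methylbut-2-enoate
Conditions: (S)-3,3-diphenyl-1-(2-methylphenyl)tetrahydro-1H,3H-pyrrolo[1,2-c][1,3,2]oxazaborole (20 mol %) activated with Tf2NH (17 mol %), 2,6-di-tert-butyl-4-methylpyridine (5 mol %), CH2Cl2, −78 °C, slow addition of 10; 2,6-lutidine, then pH 7 buffer; chromatography on Et3N-deactivated silica
Reagents that add atoms: none
Why: Proposed new method: a catalytic enantioselective Diels–Alder reaction of an ynal with an acyclic (E,E)-1,4-bis(silyloxy)diene, whose closest known reaction types are the chiral oxazaborolidinium- and acyloxyborane-catalysed cycloadditions of acetylenic aldehydes with cyclopentadiene and the oxazaborolidinium-catalysed cycloadditions of enals and quinones with silyloxy dienes; mechanistically the cationic boron binds the formyl oxygen anti to the alkyne, lowers the LUMO of the conjugated π bond and covers one face of the planar ynal with its aryl group. The six-membered carbocycle is closed by an intermolecular [4+2] cycloaddition, suprafacial on both partners, that forms C2–C3 and C4–C5 (target numbering) in one asynchronous event, with the bond from diene terminus C2 to the β-carbon of the ynal the more advanced. Regioselectivity is needed and should come from the diene: the two silyloxy termini cancel electronically, and attack through C2 leaves allyl-cation character on the tertiary C1 and the oxygen-bearing C5, which puts the C1 side chain para to the formyl-bearing carbon as the target requires; the Lewis-acid-bound ynal should sharpen this preference. The cis relationship of the two new stereocentres (C3 and C6 of 15, the future C5 and C2) follows stereospecifically from the (E,E) geometry of 10, each silyloxy group being outside in the s-cis diene. Their absolute configuration is controlled by the catalyst: with one face of the ynal plane shielded, the diene can only choose between having the formyl oxygen and boron over the diene or away from it, and the exo preference known for ynals turns face shielding into one enantiomer. Chemoselectivity is also needed against Mukaiyama-type 1,2-addition of the silyl enol ether to the formyl group and against silyl-triflimide background catalysis; low temperature, slow diene addition and the hindered pyridine are meant to secure it. The adduct is a protected dihydroarene and an enal with an acidic γ-hydrogen, so it is quenched cold, kept neutral and used at once.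

Step 9
Reactants: 15 2-(trimethylsilyl)ethyl (2E)-4-{(3R,6S)-3,6-bis{[tert-butyl(dimethyl)silyl]oxy}-4-formyl-5-[(1E)-hept-1-en-1-yl]cyclohexa-1,4-dien-1-yl}-2-methylbut-2-enoate
Product: 16 2-(trimethylsilyl)ethyl (2E)-4-{(1R,2R,5S,6R)-2,5-bis{[tert-butyl(dimethyl)silyl]oxy}-4-formyl-3-[(1E)-hept-1-en-1-yl]-7-oxabicyclo[4.1.0]hept-3-en-1-yl}-2-methylbut-2-enoate
Conditions: DMDO (1.2 equiv, acetone solution), CH2Cl2, −30 to 0 °C
Reagents that add atoms: dimethyldioxirane, CC1(C)OO1
Why: Electrophilic epoxidation with a neutral dioxirane should pick the only isolated, electron-rich alkene (trisubstituted C1=C6), since the formyl-conjugated C3=C4/heptenyl diene and the enoate are deactivated; both bulky allylic silyloxy groups sit on the same face and flank this alkene, so oxygen is delivered to the opposite face and C1 and C6 are set anti to both carbinol oxygens by substrate control.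

Step 10
Reactants: 16 2-(trimethylsilyl)ethyl (2E)-4-{(1R,2R,5S,6R)-2,5-bis{[tert-butyl(dimethyl)silyl]oxy}-4-formyl-3-[(1E)-hept-1-en-1-yl]-7-oxabicyclo[4.1.0]hept-3-en-1-yl}-2-methylbut-2-enoate
Product: 17 2-(trimethylsilyl)ethyl (2E)-4-{(1R,2R,5S,6R)-2,5-bis{[tert-butyl(dimethyl)silyl]oxy}-3-[(1E)-hept-1-en-1-yl]-4-(hydroxymethyl)-7-oxabicyclo[4.1.0]hept-3-en-1-yl}-2-methylbut-2-enoate
Conditions: NaBH4, CeCl3·7H2O, MeOH, −78 °C; pH 7 buffer
Reagents that add atoms: none
Why: Luche 1,2-reduction of the dienal, chemoselective over the ester and the epoxide; the cold, short, near-neutral conditions avoid vinylogous enolisation at C2, which would open the epoxide.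

Step 11
Reactants: 17 2-(trimethylsilyl)ethyl (2E)-4-{(1R,2R,5S,6R)-2,5-bis{[tert-butyl(dimethyl)silyl]oxy}-3-[(1E)-hept-1-en-1-yl]-4-(hydroxymethyl)-7-oxabicyclo[4.1.0]hept-3-en-1-yl}-2-methylbut-2-enoate
Product: 18 (2E)-4-{(1S,2R,5S,6R)-3-[(1E)-hept-1-en-1-yl]-2,5-dihydroxy-4-(hydroxymethyl)-7-oxabicyclo[4.1.0]hept-3-en-1-yl}-2-methylbut-2-enoic acid (CNP0087193.4)
Conditions: TASF (tris(dimethylamino)sulfonium difluorotrimethylsilicate, 6 equiv), DMF, 0 °C to rt; aqueous NH4Cl
Reagents that add atoms: none
Why: Fluoride cleaves both Si–O bonds and triggers the β-elimination of the 2-(trimethylsilyl)ethyl ester (ethene and fluorotrimethylsilane) in one global deprotection; no stereocentre is touched, and the change of the C1 descriptor from R to S is only a change in CIP priorities.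

## Compound list

1 | (2E)-2-methylbut-2-enoic acid (tiglic acid) | C/C=C(\C)C(=O)O | starting material
2 | 2-(trimethylsilyl)ethanol | C[Si](C)(C)CCO | starting material
3 | 2-(trimethylsilyl)ethyl (2E)-2-methylbut-2-enoate | C/C=C(\C)C(=O)OCC[Si](C)(C)C | intermediate
4 | 2-(trimethylsilyl)ethyl (2E)-4-bromo-2-methylbut-2-enoate | BrC/C=C(\C)C(=O)OCC[Si](C)(C)C | intermediate
5 | diethyl [(E)-2-(cyclohexylamino)ethenyl]phosphonate | CCOP(=O)(OCC)/C=C/NC1CCCCC1 | starting material
6 | 2-(trimethylsilyl)ethyl (2E)-6-(cyclohexylamino)-5-(diethoxyphosphoryl)-2-methylhexa-2,5-dienoate (enamine geometry undefined) | CCOP(=O)(OCC)C(C/C=C(\C)C(=O)OCC[Si](C)(C)C)=CNC1CCCCC1 | intermediate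
7 | {[tert-butyl(dimethyl)silyl]oxy}acetaldehyde | CC(C)(C)[Si](C)(C)OCC=O | starting material
8 | 2-(trimethylsilyl)ethyl (2E,5E)-7-{[tert-butyl(dimethyl)silyl]oxy}-5-[(E)-(cyclohexylimino)methyl]-2-methylhepta-2,5-dienoate | CC(C)(C)[Si](C)(C)OC/C=C(C/C=C(\C)C(=O)OCC[Si](C)(C)C)/C=N/C1CCCCC1 | intermediate (not isolated)
9 | 2-(trimethylsilyl)ethyl (2E,5E)-7-{[tert-butyl(dimethyl)silyl]oxy}-5-formyl-2-methylhepta-2,5-dienoate | CC(C)(C)[Si](C)(C)OC/C=C(C/C=C(\C)C(=O)OCC[Si](C)(C)C)/C=O | intermediate
10 | 2-(trimethylsilyl)ethyl (2E,5E,6E)-7-{[tert-butyl(dimethyl)silyl]oxy}-5-({[tert-butyl(dimethyl)silyl]oxy}methylidene)-2-methylhepta-2,6-dienoate | CC(C)(C)[Si](C)(C)O/C=C(C/C=C(\C)C(=O)OCC[Si](C)(C)C)/C=C/O[Si](C)(C)C(C)(C)C | intermediate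
11 | (2E)-oct-2-enal | CCCCC/C=C/C=O | starting material
12 | (3E)-1,1-dibromonona-1,3-diene | CCCCC/C=C/C=C(Br)Br | intermediate
13 | lithium (3E)-non-3-en-1-yn-1-ide | [Li]C#C/C=C/CCCCC | intermediate (not isolated)
14 | (4E)-dec-4-en-2-ynal | CCCCC/C=C/C#CC=O | intermediate
15 | 2-(trimethylsilyl)ethyl (2E)-4-{(3R,6S)-3,6-bis{[tert-butyl(dimethyl)silyl]oxy}-4-formyl-5-[(1E)-hept-1-en-1-yl]cyclohexa-1,4-dien-1-yl}-2-methylbut-2-enoate | CCCCC/C=C/C1=C(C=O)[C@H](O[Si](C)(C)C(C)(C)C)C=C(C/C=C(\C)C(=O)OCC[Si](C)(C)C)[C@@H]1O[Si](C)(C)C(C)(C)C | intermediate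
16 | 2-(trimethylsilyl)ethyl (2E)-4-{(1R,2R,5S,6R)-2,5-bis{[tert-butyl(dimethyl)silyl]oxy}-4-formyl-3-[(1E)-hept-1-en-1-yl]-7-oxabicyclo[4.1.0]hept-3-en-1-yl}-2-methylbut-2-enoate | CCCCC/C=C/C1=C(C=O)[C@H](O[Si](C)(C)C(C)(C)C)[C@H]2O[C@@]2(C/C=C(\C)C(=O)OCC[Si](C)(C)C)[C@@H]1O[Si](C)(C)C(C)(C)C | intermediate
17 | 2-(trimethylsilyl)ethyl (2E)-4-{(1R,2R,5S,6R)-2,5-bis{[tert-butyl(dimethyl)silyl]oxy}-3-[(1E)-hept-1-en-1-yl]-4-(hydroxymethyl)-7-oxabicyclo[4.1.0]hept-3-en-1-yl}-2-methylbut-2-enoate | CCCCC/C=C/C1=C(CO)[C@H](O[Si](C)(C)C(C)(C)C)[C@H]2O[C@@]2(C/C=C(\C)C(=O)OCC[Si](C)(C)C)[C@@H]1O[Si](C)(C)C(C)(C)C | intermediate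
18 | (2E)-4-{(1S,2R,5S,6R)-3-[(1E)-hept-1-en-1-yl]-2,5-dihydroxy-4-(hydroxymethyl)-7-oxabicyclo[4.1.0]hept-3-en-1-yl}-2-methylbut-2-enoic acid | CCCCC/C=C/C1=C(CO)[C@H](O)[C@H]2O[C@@]2(C/C=C(\C)C(=O)O)[C@@H]1O | target

## Step count and least certain steps

Total step count: 11. Longest linear sequence: 9 (steps 1–5 and 8–11); the ynal branch (steps 6–7) joins at step 8.

**Step 8 (key step, proposed new method).** Several things may go wrong:
- 1,2-addition of the silyl enol ether to the activated formyl group in place of cycloaddition.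
- Silyl transfer to triflimide, which would start an achiral background catalysis and erode the enantioselectivity.
- Incomplete regiocontrol, because only the alkyl group at C1 differentiates the two diene termini.
- Aromatisation of the adduct by loss of silanol.
- Geometric impurity of 10, which would lower the rate (only the (E,E) isomer has both hydrogens inside) but not change the product.

Fallback, in known chemistry and with a different source of absolute configuration: it sets out from 10 and 14 and comes back at 17. The two are combined without catalyst (toluene, 2,6-di-tert-butyl-4-methylphenol, 0 °C to rt) in a thermal Diels–Alder reaction of a known type to give the racemate of 15, racemic adduct F1. Steps 9 and 10 applied to it give racemic epoxy aldehyde F2 and racemic allylic alcohol F3. Esterification of F3 with (S)-O-methylmandelic acid (DCC, DMAP) gives two diastereomers, the (1R,2R,5S,6R) mandelate F4 and the (1S,2S,5R,6S) mandelate F5, to be separated by chromatography. Mild methanolysis of F4 (K2CO3, MeOH, 0 °C) returns 17 as a single enantiomer, and step 11 follows.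

**Step 9.** Oxygen transfer may lose chemoselectivity (attack on the heptenyl alkene of the dienal, or on a small equilibrium amount of the 2H-pyran formed by oxa-6π closure of the Z-dienal), or the facial selectivity may be lower than the two silyloxy groups suggest.

Fallback, which moves the heptenyl group behind the epoxidation: it sets out from 10 and comes back at 16. Commercial 3,3-diethoxyprop-1-yne is brominated (NBS, AgNO3 cat., acetone) to 1-bromo-3,3-diethoxyprop-1-yne F6 and hydrolysed (HCO2H) to 3-bromoprop-2-ynal F7. Cycloaddition of F7 with 10 under the conditions of step 8 gives the bromo cyclohexadiene carbaldehyde F8. DMDO epoxidation, now without a competing alkene, gives the bromo epoxy aldehyde F9. A Suzuki–Miyaura coupling of F9 with (E)-hept-1-en-1-ylboronic acid (Pd(PPh3)4, CsF, THF, rt) gives 16.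

**Step 11.** The alkoxides formed on desilylation are anti to the epoxide and may start an epoxide migration (Payne type) or an opening during the longer time the ester cleavage needs.

Fallback, which separates the two events so that no alkoxide is formed next to the epoxide: it sets out from 17 and comes back at 18. A limited amount of TBAF (THF, 0 °C) cleaves only the 2-(trimethylsilyl)ethyl ester to give the bis-silyl acid F10. HF·pyridine buffered with pyridine (THF, 0 °C) then removes both silyl ethers under weakly acidic conditions to give 18.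

**Step 3.** The ambident aza-enolate may alkylate on nitrogen, or twice, so that the olefination of step 4 gives mixtures.

Fallback, with a different formyl equivalent: it sets out from 4 and comes back at 9. Commercial diethyl {2-[methoxy(methyl)amino]-2-oxoethyl}phosphonate is C-alkylated with 4 (NaH, THF) to the phosphonoamide F11. Horner–Wadsworth–Emmons reaction of F11 with 7 (NaH, THF) gives the unsaturated N-methoxy-N-methylamide F12. Chemoselective amide reduction with Cp2Zr(H)Cl (THF, rt), which leaves esters alone, gives enal 9.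

## Further compounds

F1 | step 8 | racemate of 15: 2-(trimethylsilyl)ethyl (2E)-4-{(3R*,6S*)-3,6-bis{[tert-butyl(dimethyl)silyl]oxy}-4-formyl-5-[(1E)-hept-1-en-1-yl]cyclohexa-1,4-dien-1-yl}-2-methylbut-2-enoate (one enantiomer drawn) | CCCCC/C=C/C1=C(C=O)[C@H](O[Si](C)(C)C(C)(C)C)C=C(C/C=C(\C)C(=O)OCC[Si](C)(C)C)[C@@H]1O[Si](C)(C)C(C)(C)C
F2 | step 8 | racemate of 16: 2-(trimethylsilyl)ethyl (2E)-4-{(1R*,2R*,5S*,6R*)-2,5-bis{[tert-butyl(dimethyl)silyl]oxy}-4-formyl-3-[(1E)-hept-1-en-1-yl]-7-oxabicyclo[4.1.0]hept-3-en-1-yl}-2-methylbut-2-enoate (one enantiomer drawn) | CCCCC/C=C/C1=C(C=O)[C@H](O[Si](C)(C)C(C)(C)C)[C@H]2O[C@@]2(C/C=C(\C)C(=O)OCC[Si](C)(C)C)[C@@H]1O[Si](C)(C)C(C)(C)C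
F3 | step 8 | racemate of 17: 2-(trimethylsilyl)ethyl (2E)-4-{(1R*,2R*,5S*,6R*)-2,5-bis{[tert-butyl(dimethyl)silyl]oxy}-3-[(1E)-hept-1-en-1-yl]-4-(hydroxymethyl)-7-oxabicyclo[4.1.0]hept-3-en-1-yl}-2-methylbut-2-enoate (one enantiomer drawn) | CCCCC/C=C/C1=C(CO)[C@H](O[Si](C)(C)C(C)(C)C)[C@H]2O[C@@]2(C/C=C(\C)C(=O)OCC[Si](C)(C)C)[C@@H]1O[Si](C)(C)C(C)(C)C
F4 | step 8 | 2-(trimethylsilyl)ethyl (2E)-4-{(1R,2R,5S,6R)-2,5-bis{[tert-butyl(dimethyl)silyl]oxy}-3-[(1E)-hept-1-en-1-yl]-4-({[(2S)-2-methoxy-2-phenylacetyl]oxy}methyl)-7-oxabicyclo[4.1.0]hept-3-en-1-yl}-2-methylbut-2-enoate | CCCCC/C=C/C1=C(COC(=O)[C@@H](OC)c3ccccc3)[C@H](O[Si](C)(C)C(C)(C)C)[C@H]2O[C@@]2(C/C=C(\C)C(=O)OCC[Si](C)(C)C)[C@@H]1O[Si](C)(C)C(C)(C)C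
F5 | step 8 | 2-(trimethylsilyl)ethyl (2E)-4-{(1S,2S,5R,6S)-2,5-bis{[tert-butyl(dimethyl)silyl]oxy}-3-[(1E)-hept-1-en-1-yl]-4-({[(2S)-2-methoxy-2-phenylacetyl]oxy}methyl)-7-oxabicyclo[4.1.0]hept-3-en-1-yl}-2-methylbut-2-enoate | CCCCC/C=C/C1=C(COC(=O)[C@@H](OC)c3ccccc3)[C@@H](O[Si](C)(C)C(C)(C)C)[C@@H]2O[C@]2(C/C=C(\C)C(=O)OCC[Si](C)(C)C)[C@H]1O[Si](C)(C)C(C)(C)C
F6 | step 9 | 1-bromo-3,3-diethoxyprop-1-yne | BrC#CC(OCC)OCC
F7 | step 9 | 3-bromoprop-2-ynal | BrC#CC=O
F8 | step 9 | 2-(trimethylsilyl)ethyl (2E)-4-[(3R,6S)-5-bromo-3,6-bis{[tert-butyl(dimethyl)silyl]oxy}-4-formylcyclohexa-1,4-dien-1-yl]-2-methylbut-2-enoate | BrC1=C(C=O)[C@H](O[Si](C)(C)C(C)(C)C)C=C(C/C=C(\C)C(=O)OCC[Si](C)(C)C)[C@@H]1O[Si](C)(C)C(C)(C)C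
F9 | step 9 | 2-(trimethylsilyl)ethyl (2E)-4-[(1R,2S,5S,6R)-3-bromo-2,5-bis{[tert-butyl(dimethyl)silyl]oxy}-4-formyl-7-oxabicyclo[4.1.0]hept-3-en-1-yl]-2-methylbut-2-enoate | BrC1=C(C=O)[C@H](O[Si](C)(C)C(C)(C)C)[C@H]2O[C@@]2(C/C=C(\C)C(=O)OCC[Si](C)(C)C)[C@@H]1O[Si](C)(C)C(C)(C)C
F10 | step 11 | (2E)-4-{(1R,2R,5S,6R)-2,5-bis{[tert-butyl(dimethyl)silyl]oxy}-3-[(1E)-hept-1-en-1-yl]-4-(hydroxymethyl)-7-oxabicyclo[4.1.0]hept-3-en-1-yl}-2-methylbut-2-enoic acid | CCCCC/C=C/C1=C(CO)[C@H](O[Si](C)(C)C(C)(C)C)[C@H]2O[C@@]2(C/C=C(\C)C(=O)O)[C@@H]1O[Si](C)(C)C(C)(C)C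
F11 | step 3 | 2-(trimethylsilyl)ethyl (2E)-5-(diethoxyphosphoryl)-6-[methoxy(methyl)amino]-2-methyl-6-oxohex-2-enoate (racemic at C5) | CCOP(=O)(OCC)C(C/C=C(\C)C(=O)OCC[Si](C)(C)C)C(=O)N(C)OC
F12 | step 3 | 2-(trimethylsilyl)ethyl (2E,5E)-7-{[tert-butyl(dimethyl)silyl]oxy}-5-[methoxy(methyl)carbamoyl]-2-methylhepta-2,5-dienoate | CC(C)(C)[Si](C)(C)OC/C=C(C/C=C(\C)C(=O)OCC[Si](C)(C)C)/C(=O)N(C)OC
A1 | alternative 1 | methyl (2E)-4-[5-bromo-4-({[tert-butyl(dimethyl)silyl]oxy}methyl)-3,3-dimethoxy-6-oxocyclohexa-1,4-dien-1-yl]-2-methylbut-2-enoate | COC(=O)/C(C)=C/CC1=CC(OC)(OC)C(CO[Si](C)(C)C(C)(C)C)=C(Br)C1=O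
A2 | alternative 1 | methyl (2E)-4-[(1R,6S)-3-bromo-4-({[tert-butyl(dimethyl)silyl]oxy}methyl)-5,5-dimethoxy-2-oxo-7-oxabicyclo[4.1.0]hept-3-en-1-yl]-2-methylbut-2-enoate | BrC1=C(CO[Si](C)(C)C(C)(C)C)C(OC)(OC)[C@H]2O[C@@]2(C/C=C(\C)C(=O)OC)C1=O
A3 | alternative 2 | methyl (2E)-4-{4-({[tert-butyl(dimethyl)silyl]oxy}methyl)-3-[(1E)-hept-1-en-1-yl]-7-oxabicyclo[4.1.0]hepta-2,4-dien-1-yl}-2-methylbut-2-enoate (racemic, in equilibrium with its oxepin) | CCCCC/C=C/C1=CC2(C/C=C(\C)C(=O)OC)OC2C=C1CO[Si](C)(C)C(C)(C)C
A4 | alternative 2 | methyl (2E)-4-{9-({[tert-butyl(dimethyl)silyl]oxy}methyl)-8-[(1E)-hept-1-en-1-yl]-3,6,7-trioxatricyclo[3.2.2.0(2,4)]non-8-en-2-yl}-2-methylbut-2-enoate (racemic, epoxide anti to the peroxide bridge, one enantiomer drawn) | CCCCC/C=C/C1=C(CO[Si](C)(C)C(C)(C)C)[C@H](O3)[C@H]2O[C@@]2(C/C=C(\C)C(=O)OC)[C@@H]1O3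
A5 | alternative 3 | methyl (2E)-4-[(2R,3R)-3-[(1S)-1-{[tert-butyl(dimethyl)silyl]oxy}-2-({[tert-butyl(dimethyl)silyl]oxy}methyl)prop-2-en-1-yl]-2-[(1R)-1-{[tert-butyl(dimethyl)silyl]oxy}prop-2-yn-1-yl]oxiran-2-yl]-2-methylbut-2-enoate | C=C(CO[Si](C)(C)C(C)(C)C)[C@H](O[Si](C)(C)C(C)(C)C)[C@H]1O[C@@]1(C/C=C(\C)C(=O)OC)[C@@H](C#C)O[Si](C)(C)C(C)(C)C
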